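**Plan**
- Target: 2,4-dimethoxy-6-tricosylphenol (side chain C1' on the ring to C23' = CH3). Retrosynthetic cuts, in order: (i) the CH2–CH2 bond C14'–C15', giving two carboxylic acids as N-hydroxyphthalimide esters; (ii) a temporary C2'=C3' alkene by cross-metathesis, back to an allylarene and erucic acid; (iii) the ring C6–C1' bond by aromatic Claisen rearrangement.
- Forward: O-allylation and [3,3] shift put C1'–C3' on the ring; benzyl protection; metathesis with erucic acid adds C4'–C14' and the carboxyl handle; an electroreductive double decarboxylation joins C15'–C23' from decanoic acid; one hydrogenation removes alkene and benzyl group.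
- Enabling feature: from C4' to C23' the chain is a bare polymethylene string, so C14' and C15' are two unactivated CH2 groups of like polarity. Each is the carbon next to the carboxyl of a fatty acid (C2 of a 15-arylpentadecenoic acid, C2 of decanoic acid) and can be released as a primary radical by loss of CO2. The only electron-rich unit, the 1-hydroxy-2,4-dimethoxybenzene ring, lies 14 carbons away and is inert at a cathode.
- On the ring, C6 is the only unsubstituted position ortho to O1 (C2 and C4 carry OMe), so the sigmatropic shift can end nowhere else.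
- Stereochemistry: the target has no stereocentre; the E/Z geometry of the temporary alkene is erased in the last step.

Key step: step 7

Remark: the target is achiral (no stereocentre, no stereogenic double bond), so no enantiocontrol is needed. 2,4-Dimethoxyphenol, erucic acid and decanoic acid are taken as commercial. The temporary alkene is expected as an E/Z mixture (E drawn); both isomers converge in step 8.

**Step 1**
Reactants: 1 2,4-dimethoxyphenol; 2 allyl bromide
Product: 3 1-(allyloxy)-2,4-dimethoxybenzene
Conditions: K2CO3, acetone, reflux, under Ar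
Reagents that add atoms: none
Why: Williamson ether synthesis; the phenoxide is the only nucleophile and allyl bromide a reactive SN2 electrophile.

**Step 2**
Reactants: 3 1-(allyloxy)-2,4-dimethoxybenzene
Product: 5 2-allyl-4,6-dimethoxyphenol, via 6-allyl-2,4-dimethoxycyclohexa-2,4-dien-1-one 4 (not isolated)
Conditions: PhNEt2 (degassed), 200 °C, Ar
Reagents that add atoms: none
Why: Aromatic Claisen rearrangement; the [3,3] shift can deliver the allyl terminus productively only to C6, because C2 and C4 carry OMe and only dienone 4 can tautomerise to a phenol.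

**Step 3**
Reactants: 5 2-allyl-4,6-dimethoxyphenol
Product: 6 1-allyl-2-(benzyloxy)-3,5-dimethoxybenzene
Conditions: BnBr, K2CO3, DMF, rt
Reagents that add atoms: benzyl bromide, BrCc1ccccc1
Why: Williamson benzylation masks the acidic, oxidation-prone phenol for the metathesis, acylation and electrolysis steps, and the benzyl group leaves in the final hydrogenation.

**Step 4**
Reactants: 6 1-allyl-2-(benzyloxy)-3,5-dimethoxybenzene; 7 erucic acid ((Z)-docos-13-enoic acid)
Product: 8 (E)-15-[2-(benzyloxy)-3,5-dimethoxyphenyl]pentadec-13-enoic acid
Conditions: 7 (3 equiv), Hoveyda–Grubbs II (3 mol%), 1,4-benzoquinone (10 mol%), CH2Cl2, 40 °C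
Reagents that add atoms: none
Why: Ru-catalysed olefin cross-metathesis exchanges the =CH2 terminus of 6 for the =CH(CH2)11CO2H half of erucic acid, whose Δ13 alkene places exactly eleven methylenes before the carboxyl; the free acid is tolerated, benzoquinone should suppress migration of the allylic double bond, and acid–base extraction removes the neutral cross product carrying the octyl half.

**Step 5**
Reactants: 8 (E)-15-[2-(benzyloxy)-3,5-dimethoxyphenyl]pentadec-13-enoic acid
Product: 9 1,3-dioxoisoindolin-2-yl (E)-15-[2-(benzyloxy)-3,5-dimethoxyphenyl]pentadec-13-enoate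
Conditions: N-hydroxyphthalimide, DIC, DMAP (cat.), CH2Cl2, rt
Reagents that add atoms: N-hydroxyphthalimide, O=C1c2ccccc2C(=O)N1O
Why: Carbodiimide (Steglich-type) esterification gives the redox-active ester that activates the carboxyl carbon for reductive decarboxylation.

**Step 6**
Reactants: 10 decanoic acid
Product: 11 1,3-dioxoisoindolin-2-yl decanoate
Conditions: N-hydroxyphthalimide, DIC, DMAP (cat.), CH2Cl2, rt
Reagents that add atoms: N-hydroxyphthalimide, O=C1c2ccccc2C(=O)N1O
Why: The same carbodiimide esterification turns the cheap C10 acid into the nonyl radical precursor.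

**Step 7**
Reactants: 9 1,3-dioxoisoindolin-2-yl (E)-15-[2-(benzyloxy)-3,5-dimethoxyphenyl]pentadec-13-enoate; 11 1,3-dioxoisoindolin-2-yl decanoate
Product: 12 (E)-2-(benzyloxy)-1,5-dimethoxy-3-(tricos-2-en-1-yl)benzene
Conditions: 9 (1 equiv), 11 (3 equiv), NiCl2·6H2O (20 mol%), 2,6-bis(pyrazol-1-yl)pyridine (20 mol%), AgNO3 (0.3 equiv), NaI, DMF/THF, Zn(+)/RVC(−), constant current, rt; then 1 M HCl
Reagents that add atoms: none
Why: Each N-acyloxyphthalimide takes up one electron at the silver-coated cathode or from low-valent nickel and fragments to phthalimide anion, CO2 and a primary alkyl radical; the tridentate-N-ligated nickel centre captures the two radicals in turn and reductive elimination from the dialkylnickel forms the C(sp3)–C(sp3) bond, with the zinc anode supplying the two electrons. The closest known reaction type is the Ni-electrocatalytic doubly decarboxylative coupling of two alkyl redox-active esters, a reductive counterpart of the mixed Kolbe electrolysis that is established for primary–primary unions of fatty chains. No ring is closed and no stereocentre is formed, since the new bond joins two CH2 groups. The selectivity needed is cross- over homo-coupling, which is statistical for two unbiased primary radicals; the threefold excess of the cheap ester 11 should channel 9 into 12, and octadecane and the bis-aryl C28 dimer differ enough in polarity and size to be separated. The cathodic manifold should leave untouched the electron-rich trioxygenated ring (which an anodic Kolbe coupling would oxidise), the benzyl ether and the disubstituted alkene, which is too far from the radical centre to cyclise.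

**Step 8**
Reactants: 12 (E)-2-(benzyloxy)-1,5-dimethoxy-3-(tricos-2-en-1-yl)benzene
Product: 13 2,4-dimethoxy-6-tricosylphenol
Conditions: H2 (1 atm), 10% Pd/C, EtOAc/THF, 40 °C; work-up under Ar
Reagents that add atoms: none
Why: Heterogeneous hydrogenation should saturate the disubstituted alkene and hydrogenolyse the benzylic C–O bond in one operation, while the arene and the aryl methyl ethers are inert.

**Compound list**
1 | 2,4-dimethoxyphenol | COc1ccc(O)c(OC)c1 | starting material
2 | allyl bromide | C=CCBr | starting material
3 | 1-(allyloxy)-2,4-dimethoxybenzene | C=CCOc1ccc(OC)cc1OC | intermediate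
4 | 6-allyl-2,4-dimethoxycyclohexa-2,4-dien-1-one (racemic, transient) | C=CCC1C=C(OC)C=C(OC)C1=O | intermediate
5 | 2-allyl-4,6-dimethoxyphenol | C=CCc1cc(OC)cc(OC)c1O | intermediate
6 | 1-allyl-2-(benzyloxy)-3,5-dimethoxybenzene | C=CCc1cc(OC)cc(OC)c1OCc1ccccc1 | intermediate
7 | erucic acid, (Z)-docos-13-enoic acid | CCCCCCCC/C=C\CCCCCCCCCCCC(=O)O | starting material
8 | (E)-15-[2-(benzyloxy)-3,5-dimethoxyphenyl]pentadec-13-enoic acid | OC(=O)CCCCCCCCCCC/C=C/Cc1cc(OC)cc(OC)c1OCc1ccccc1 | intermediate
9 | 1,3-dioxoisoindolin-2-yl (E)-15-[2-(benzyloxy)-3,5-dimethoxyphenyl]pentadec-13-enoate | O=C(CCCCCCCCCCC/C=C/Cc1cc(OC)cc(OC)c1OCc1ccccc1)ON1C(=O)c2ccccc2C1=O | intermediate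
10 | decanoic acid | CCCCCCCCCC(=O)O | starting material
11 | 1,3-dioxoisoindolin-2-yl decanoate | CCCCCCCCCC(=O)ON1C(=O)c2ccccc2C1=O | intermediate
12 | (E)-2-(benzyloxy)-1,5-dimethoxy-3-(tricos-2-en-1-yl)benzene | CCCCCCCCCCCCCCCCCCCC/C=C/Cc1cc(OC)cc(OC)c1OCc1ccccc1 | intermediate
13 | 2,4-dimethoxy-6-tricosylphenol | CCCCCCCCCCCCCCCCCCCCCCCc1cc(OC)cc(OC)c1O | target

**Step count:** 8 steps in total; longest linear sequence 7 steps (steps 1, 2, 3, 4, 5, 7, 8).

**Steps most likely to fail**

1. Step 7. The two primary radicals are unbiased, so homo-coupling and hydrodecarboxylation (protonation of alkylnickel species or hydrogen abstraction from the solvent) may consume 9, and waxy deposits may passivate the cathode. The fallback sets out from 9 and returns at 12. It is a nickel-catalysed decarboxylative Negishi alkyl–alkyl coupling, in which the nonyl partner is a preformed nucleophile and cross-selectivity is no longer statistical. Commercial nonylmagnesium bromide would be transmetalated with ZnCl2 (0.5 equiv, THF) to dinonylzinc F1. F1 (2 equiv) would then be added to 9 with NiCl2·glyme (20 mol%) and 4,4'-di-tert-butyl-2,2'-bipyridine (40 mol%) in THF/DMF at rt to give 12.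

2. Step 4. The arylallyl terminus is partitioned statistically between the two halves of the internal olefin, 6 may self-metathesise, and ruthenium hydride species may move the double bond into conjugation with the ring, which would shorten the chain by one carbon. The fallback sets out from 6 and returns at 13 through the saturated series. Hydroboration of 6 with 9-BBN-H (THF, rt) should give B-{3-[2-(benzyloxy)-3,5-dimethoxyphenyl]propyl}-9-borabicyclo[3.3.1]nonane F2. F2 would be coupled in the same pot with commercial methyl 12-bromododecanoate (Pd(OAc)2, PCy3, K3PO4·H2O, THF, rt; alkyl–alkyl Suzuki–Miyaura coupling) to methyl 15-[2-(benzyloxy)-3,5-dimethoxyphenyl]pentadecanoate F3. Saponification (LiOH, THF/H2O) should give 15-[2-(benzyloxy)-3,5-dimethoxyphenyl]pentadecanoic acid F4, and N-hydroxyphthalimide/DIC its ester 1,3-dioxoisoindolin-2-yl 15-[2-(benzyloxy)-3,5-dimethoxyphenyl]pentadecanoate F5. Electrolysis of F5 with 11 under the conditions of step 7 should give 2-(benzyloxy)-1,5-dimethoxy-3-tricosylbenzene F6, and hydrogenolysis (H2, Pd/C) of F6 gives 13.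

3. Step 8. Traces of iodide, zinc or nickel carried over from the electrolysis may poison the palladium, the waxy substrate may be poorly soluble so that hydrogenolysis of the hindered benzyl ether stalls, and the electron-rich product phenol may be oxidised by air. The fallback sets out from 12 and returns at 13 with no metal catalyst. Debenzylation with BCl3 and pentamethylbenzene (CH2Cl2, −78 °C) should give (E)-2,4-dimethoxy-6-(tricos-2-en-1-yl)phenol F7. Diimide reduction of F7 (TsNHNH2, NaOAc, THF/H2O, reflux, under Ar) then gives 13.

**Further compounds**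
F1 | step 7 | dinonylzinc | CCCCCCCCC[Zn]CCCCCCCCC
F2 | step 4 | B-{3-[2-(benzyloxy)-3,5-dimethoxyphenyl]propyl}-9-borabicyclo[3.3.1]nonane | COc1cc(OC)c(OCc2ccccc2)c(CCCB2C3CCCC2CCC3)c1
F3 | step 4 | methyl 15-[2-(benzyloxy)-3,5-dimethoxyphenyl]pentadecanoate | COC(=O)CCCCCCCCCCCCCCc1cc(OC)cc(OC)c1OCc1ccccc1
F4 | step 4 | 15-[2-(benzyloxy)-3,5-dimethoxyphenyl]pentadecanoic acid | OC(=O)CCCCCCCCCCCCCCc1cc(OC)cc(OC)c1OCc1ccccc1
F5 | step 4 | 1,3-dioxoisoindolin-2-yl 15-[2-(benzyloxy)-3,5-dimethoxyphenyl]pentadecanoate | O=C(CCCCCCCCCCCCCCc1cc(OC)cc(OC)c1OCc1ccccc1)ON1C(=O)c2ccccc2C1=O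
F6 | step 4 | 2-(benzyloxy)-1,5-dimethoxy-3-tricosylbenzene | CCCCCCCCCCCCCCCCCCCCCCCc1cc(OC)cc(OC)c1OCc1ccccc1
F7 | step 8 | (E)-2,4-dimethoxy-6-(tricos-2-en-1-yl)phenol | CCCCCCCCCCCCCCCCCCCC/C=C/Cc1cc(OC)cc(OC)c1O
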